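## Retrosynthetic overview

1. Target 31 ⇐ acetylation of the C11 carbinol and C3–O/C16 lactonisation (ε-lactone, last ring); C15 from hydroboration of a C14 isopropenyl group; C11 carbinol from MeMgBr and a C11 ketone.
2. Cyclohexane (C1, C10–C14) ⇐ Diels–Alder reaction of methyl vinyl ketone with a 2-ethoxydiene (C1=C10–C11=C12) on the oxa-bridged bicycle; C3 carbinol from MeMgBr and the ring-expanded C3 ketone.
3. Nine-membered oxonene (O, C2–C9) and ten-membered carbocycle ⇐ Claisen ring expansion of a seven-membered 1,4-dioxepane (O, C2, C3, O′, C7, C8, C9) that gold closes in the same flask.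
4. Enabling feature: the cis-2,5-disubstituted oxolane (C2 and C9 flank the ring oxygen) holds the C2 ethynyl group (C3≡C4) and the C9 arm CH2–C(Me)(OH)–CH=CH2 on one face. O′–C3 closure therefore gives an exocyclic enol ether C3=C4 beside the C7 vinyl group (C6=C5), an allyl vinyl ether whose C7–O′ bond lies inside the seven-membered ring.
5. Oxolane ⇐ γ-lactone with one catalyst-set stereocentre (C2, asymmetric transfer hydrogenation of an ynone). Ring order: oxolane → [dioxepane] → oxonene/carbocycle → cyclohexane → ε-lactone.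

Key step: step 10

Remarks on the chemistry (assumptions):
- Atom numbers are cladiellin numbers: the ring oxygen bridges C2 and C9; C1/C10 are the ring-fusion carbons; C3 carries Me and O; C6=C7 is the Z alkene; C11 carries Me and OAc; C14 carries the C15(Me)–C16(=O) arm. O′ is the oxygen on C7. The target is (1S,2S,3S,6Z,9S,10R,11R,14R,15R).
- The C7 carbinol centre made in step 8 is not controlled and becomes sp2 in step 10. Compounds 12–14 are therefore carried as C7 epimer mixtures and their SMILES leave C7 undefined.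
- The sense of the transfer hydrogenation ((S,S)-catalyst → (S)-carbinol) and of (−)-Ipc2BH (→ 15R) is taken from the usual behaviour of these reagents with ynones and 2-substituted 1-alkenes.

## Route

Step 1
Reactants: 1 methyl 4-chloro-4-oxobutanoate; 2 bis(trimethylsilyl)acetylene
Product: 3 methyl 4-oxo-6-(trimethylsilyl)hex-5-ynoate
Conditions: AlCl3, CH2Cl2, 0 °C
Reagents that add atoms: none
Why: Friedel–Crafts-type acylation of the alkynylsilane (ipso substitution of one silyl group) should give the silyl ynone without touching the ester.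

Step 2
Reactants: 3 methyl 4-oxo-6-(trimethylsilyl)hex-5-ynoate
Product: 5 (S)-5-[(trimethylsilyl)ethynyl]oxolan-2-one, via hydroxy ester 4 (not isolated)
Conditions: RuCl[(S,S)-TsDPEN](p-cymene) (1 mol %), i-PrOH, 23 °C; then PPTS (cat.), PhMe, 80 °C
Reagents that add atoms: none
Why: Noyori asymmetric transfer hydrogenation of the ynone should set C2 as (S) by catalyst control (the alkynyl group takes the role of the aryl group), and the γ-hydroxy ester then lactonises under acid catalysis.

Step 3
Reactants: 5 (S)-5-[(trimethylsilyl)ethynyl]oxolan-2-one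
Product: 6 (3R,5S)-3-hydroxy-5-[(trimethylsilyl)ethynyl]oxolan-2-one
Conditions: NaHMDS, THF, −78 °C; 2-(phenylsulfonyl)-3-phenyloxaziridine; NH4Cl
Reagents that add atoms: 2-(phenylsulfonyl)-3-phenyloxaziridine, O=S(=O)(N1OC1c1ccccc1)c1ccccc1
Why: Enolate oxidation with the Davis oxaziridine should deliver oxygen to C10 anti to the C2 alkynyl group (trans-3,5), the usual substrate control in γ-substituted butyrolactones.

Step 4
Reactants: 6 (3R,5S)-3-hydroxy-5-[(trimethylsilyl)ethynyl]oxolan-2-one
Product: 7 (3R,5S)-3-(tert-butyldimethylsilyloxy)-5-[(trimethylsilyl)ethynyl]oxolan-2-one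
Conditions: TBSCl, imidazole, DMF, 23 °C
Reagents that add atoms: tert-butyldimethylsilyl chloride, CC(C)(C)[Si](C)(C)Cl
Why: Standard silylation of the secondary alcohol; the silyl ether later steers the reduction in step 6 and masks the C10 oxygen until step 12.

Step 5
Reactants: 7 (3R,5S)-3-(tert-butyldimethylsilyloxy)-5-[(trimethylsilyl)ethynyl]oxolan-2-one
Product: 8 (3R,5S)-3-(tert-butyldimethylsilyloxy)-2-(2-methylallyl)-5-[(trimethylsilyl)ethynyl]oxolan-2-ol (anomer mixture)
Conditions: 2-methylallylmagnesium chloride (1.2 equiv), THF, −78 °C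
Reagents that add atoms: 2-methylallylmagnesium chloride, CC(=C)C[Mg]Cl
Why: Grignard mono-addition to the lactone should stop at the magnesium lactolate at low temperature, as in C-glycoside syntheses from sugar lactones; the anomeric centre is removed in step 6.

Step 6
Reactants: 8 (3R,5S)-3-(tert-butyldimethylsilyloxy)-2-(2-methylallyl)-5-[(trimethylsilyl)ethynyl]oxolan-2-ol
Product: 9 (2S,3R,5S)-3-(tert-butyldimethylsilyloxy)-2-(2-methylallyl)-5-[(trimethylsilyl)ethynyl]oxolane
Conditions: Et3SiH, BF3·OEt2, CH2Cl2, −78 °C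
Reagents that add atoms: none
Why: Ionic reduction of the lactol through the cyclic oxocarbenium ion should place hydride cis to the adjacent silyloxy group (inside attack) and anti to the C2 alkynyl group, which sets C9 with the C8 chain cis to the alkyne (2,5-cis oxolane).

Step 7
Reactants: 9 (2S,3R,5S)-3-(tert-butyldimethylsilyloxy)-2-(2-methylallyl)-5-[(trimethylsilyl)ethynyl]oxolane
Product: 11 1-[(2S,3R,5S)-3-(tert-butyldimethylsilyloxy)-5-[(trimethylsilyl)ethynyl]oxolan-2-yl]propan-2-one, via ozonide 10 (not isolated)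
Conditions: O3, CH2Cl2, −78 °C; Me2S
Reagents that add atoms: ozone, [O-][O+]=O
Why: Ozonolysis should cleave the electron-rich 1,1-disubstituted alkene much faster than the silyl alkyne and give the methyl ketone (C7) after reductive work-up.

Step 8
Reactants: 11 1-[(2S,3R,5S)-3-(tert-butyldimethylsilyloxy)-5-[(trimethylsilyl)ethynyl]oxolan-2-yl]propan-2-one
Product: 12 1-[(2S,3R,5S)-3-(tert-butyldimethylsilyloxy)-5-[(trimethylsilyl)ethynyl]oxolan-2-yl]-2-methylbut-3-en-2-ol (C7 epimer mixture)
Conditions: vinylMgBr, THF, −78 °C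
Reagents that add atoms: vinylmagnesium bromide, C=C[Mg]Br
Why: Grignard 1,2-addition at low temperature (to avoid β-elimination of the ring oxygen) should give the tertiary allylic alcohol; C7 is not reliably controlled and need not be, because it is destroyed in step 10.

Step 9
Reactants: 12 1-[(2S,3R,5S)-3-(tert-butyldimethylsilyloxy)-5-[(trimethylsilyl)ethynyl]oxolan-2-yl]-2-methylbut-3-en-2-ol
Product: 13 1-[(2S,3R,5S)-3-(tert-butyldimethylsilyloxy)-5-ethynyloxolan-2-yl]-2-methylbut-3-en-2-ol (C7 epimer mixture)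
Conditions: K2CO3 (cat.), MeOH, 23 °C
Reagents that add atoms: none
Why: Base-catalysed methanolysis should cleave only the alkynyl C–Si bond and leave the secondary TBS ether in place.

Step 10
Reactants: 13 1-[(2S,3R,5S)-3-(tert-butyldimethylsilyloxy)-5-ethynyloxolan-2-yl]-2-methylbut-3-en-2-ol
Product: 15 (1S,8S,9R,5Z)-9-(tert-butyldimethylsilyloxy)-6-methyl-11-oxabicyclo[6.2.1]undec-5-en-2-one (C3 ketone and Z-C6=C7 in cladiellin numbering), via enol ether 14 (not isolated)
Conditions: JohnPhosAu(MeCN)SbF6 (5 mol %), 4 Å MS, PhMe, 23 °C, then 110 °C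
Reagents that add atoms: none
Why: Proposed new method: the cationic gold(I) catalyst activates the terminal alkyne (C3≡C4) and the C7 tertiary allylic hydroxyl adds at the internal carbon C3 (Markovnikov, 7-exo-dig), closing the 1,4-dioxepane (O, C2, C3, O′, C7, C8, C9) as the bridged 2-methylene-7-vinyl enol ether 14; on warming, this allyl vinyl ether undergoes a [3,3] Claisen shift (C4–C5 made, C7–O′ broken) that expels O′ from the seven-membered ring and inserts C4–C5–C6, so the nine-membered oxonene and the ten-membered carbocycle arise together by a two-atom ring expansion. The closest known reactions are the gold-catalysed intermolecular hydroalkoxylation of alkynes with allylic alcohols followed by Claisen rearrangement and the Tebbe methylenation–Claisen ring expansion of vinyl-substituted lactones (2-methylene-6-vinyl oxacycles to 4-cycloalkenones); new here are the 7-exo closure by a tertiary alcohol and the telescoping into the ring expansion. No stereocentre is created: C7 becomes sp2 and only the C6=C7 geometry is set, and the four-atom tether (C8–C9–O–C2) between C7 and C3 allows only a chair-like array with C8 axial (gauche C8–C7–O′–C3 torsion), which should give the Z alkene from either C7 epimer, the two epimers reacting on opposite faces of the dioxepane. The selectivities needed are O-attack at C3 rather than C4 and cyclisation rather than hydration or ionisation of the tertiary allylic alcohol; they are secured by the cis-2,5 arrangement on the oxolane that keeps hydroxyl and alkyne within reach, by the Markovnikov preference of gold-activated terminal alkynes and by dry, non-nucleophilic conditions. C2 is a bridgehead of 14, which blocks both isomerisation of the exocyclic enol ether into the ring and epimerisation at C2, and the exo silyloxy group at C10 lies away from the reacting bridge.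

Step 11
Reactants: 15 (1S,8S,9R,5Z)-9-(tert-butyldimethylsilyloxy)-6-methyl-11-oxabicyclo[6.2.1]undec-5-en-2-one
Product: 16 (1S,2S,8S,9R,5Z)-9-(tert-butyldimethylsilyloxy)-2,6-dimethyl-11-oxabicyclo[6.2.1]undec-5-en-2-ol
Conditions: MeMgBr, THF, −78 °C
Reagents that add atoms: methylmagnesium bromide, C[Mg]Br
Why: Grignard 1,2-addition to the ring-held C3 ketone should take place on the face syn to the bridging oxygen and anti to C1 (the other face is screened by the endo C1–H of the two-carbon bridge), which sets C3 (S) with the hydroxyl turned towards C1, the sense known for methyl additions to 3-oxo oxa-bridged nine-membered rings of this family.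

Step 12
Reactants: 16 (1S,2S,8S,9R,5Z)-9-(tert-butyldimethylsilyloxy)-2,6-dimethyl-11-oxabicyclo[6.2.1]undec-5-en-2-ol
Product: 17 (1S,2S,8S,9R,5Z)-2,6-dimethyl-11-oxabicyclo[6.2.1]undec-5-ene-2,9-diol
Conditions: TBAF, THF, 23 °C
Reagents that add atoms: none
Why: Fluoride desilylation should free the C10 hydroxyl without affecting the alkene or the tertiary alcohol.

Step 13
Reactants: 17 (1S,2S,8S,9R,5Z)-2,6-dimethyl-11-oxabicyclo[6.2.1]undec-5-ene-2,9-diol
Product: 18 (1S,2S,8S,5Z)-2-hydroxy-2,6-dimethyl-11-oxabicyclo[6.2.1]undec-5-en-9-one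
Conditions: Dess–Martin periodinane, NaHCO3, CH2Cl2, 23 °C
Reagents that add atoms: none
Why: Dess–Martin oxidation should convert only the secondary C10 alcohol to the ketone; the tertiary C3 alcohol cannot be oxidised and a hemiketal between them would be a strained dioxanorbornane.

Step 14
Reactants: 18 (1S,2S,8S,5Z)-2-hydroxy-2,6-dimethyl-11-oxabicyclo[6.2.1]undec-5-en-9-one
Product: 19 (1S,2S,8S,5Z)-2-hydroxy-2,6-dimethyl-11-oxabicyclo[6.2.1]undeca-5,9-dien-9-yl trifluoromethanesulfonate
Conditions: KHMDS (2.2 equiv), THF, −78 °C; PhNTf2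
Reagents that add atoms: N-phenylbis(trifluoromethanesulfonimide), O=S(=O)(N(c1ccccc1)S(=O)(=O)C(F)(F)F)C(F)(F)F
Why: Kinetic enolate triflation should occur towards C1 because C9 is a bridgehead, and the hindered tertiary potassium alkoxide at C3 should not be sulfonylated by the mild N-triflyl donor.

Step 15
Reactants: 19 (1S,2S,8S,5Z)-2-hydroxy-2,6-dimethyl-11-oxabicyclo[6.2.1]undeca-5,9-dien-9-yl trifluoromethanesulfonate
Product: 20 (1S,2S,8S,5Z)-9-(1-ethoxyvinyl)-2,6-dimethyl-11-oxabicyclo[6.2.1]undeca-5,9-dien-2-ol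
Conditions: tributyl(1-ethoxyvinyl)stannane, Pd(PPh3)4 (cat.), LiCl, THF, 65 °C
Reagents that add atoms: tributyl(1-ethoxyvinyl)stannane, CCCC[Sn](CCCC)(CCCC)C(=C)OCC
Why: Stille coupling of the enol triflate should install C11–C12 as an electron-rich 2-ethoxydiene (C1=C10–C11=C12) and tolerates the free alcohol and the ring alkene.

Step 16
Reactants: 20 (1S,2S,8S,5Z)-9-(1-ethoxyvinyl)-2,6-dimethyl-11-oxabicyclo[6.2.1]undeca-5,9-dien-2-ol
Product: 22 tricyclic enol ether (1S,2S,3S,6Z,9S,14R)-14-acetyl-11-ethoxy-2,9-epoxy-3-hydroxy-3,7-dimethyl-cyclohexane-fused oxonene with C10=C11 (cladiellin numbering; acetyl trans to C2), via endo adduct 21 (not isolated)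
Conditions: methyl vinyl ketone, BHT, PhMe, 110 °C (sealed tube); then K2CO3, MeOH, 23 °C
Reagents that add atoms: methyl vinyl ketone, CC(=O)C=C
Why: Diels–Alder reaction of the 2-ethoxydiene with the enone (ethoxy carbon para to the acyl-bearing carbon) should occur on the exo face of the oxa-bridged diene, opposite the six-carbon bridge, which sets C1 with H1 syn to C3, and the base treatment then moves the epimerisable C14 acetyl group of the kinetic endo adduct to the equatorial position trans to C2.

Step 17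
Reactants: 22 tricyclic enol ether with C14 acetyl group
Product: 23 tricyclic enol ether (1S,2S,3S,6Z,9S,14R) with C14 isopropenyl group (C10=C11 ethyl enol ether and C3 hydroxyl retained)
Conditions: Ph3PCH3Br, KOt-Bu (excess), THF, 0 → 23 °C
Reagents that add atoms: methyltriphenylphosphonium bromide, C[P+](c1ccccc1)(c1ccccc1)c1ccccc1.[Br-]
Why: Wittig methylenation should convert the methyl ketone into the isopropenyl group while the C11 carbonyl is still masked as the enol ether; C14 is already in its thermodynamic configuration, so the basic conditions cannot scramble it.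

Step 18
Reactants: 23 tricyclic enol ether with C14 isopropenyl group
Product: 24 tricyclic ketone (1S,2S,3S,6Z,9S,10R,14R)-3-hydroxy-14-isopropenyl-3,7-dimethyl-2,9-epoxy-cladiell-6-en-11-one (11-nor-methyl; cis ring fusion)
Conditions: 0.5 M HCl, THF/H2O, 0 °C
Reagents that add atoms: water, O
Why: Mild acid hydrolysis of the enol ether should unveil the C11 ketone, and C10, now α to the carbonyl, should settle under thermodynamic control with the cyclohexanone cis-fused on the exo side of the oxolane (H10 syn to H1); the acid is kept weak to avoid transannular attack of the C3 hydroxyl on the C6=C7 alkene.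

Step 19
Reactants: 24 tricyclic C11 ketone
Product: 25 diol (1S,2S,3S,6Z,9S,10R,11R,14R)-14-isopropenyl-3,7,11-trimethyl-2,9-epoxy-cladiell-6-ene-3,11-diol
Conditions: MeMgBr (excess), THF, −78 → 0 °C
Reagents that add atoms: methylmagnesium bromide, C[Mg]Br
Why: Grignard addition should come from the convex face of the cis-fused cyclohexanone, anti to the axial C10–C9 bond, which places the methyl group cis to H10 and the hydroxyl cis to C9 (11R).

Step 20
Reactants: 25 diol with C14 isopropenyl group
Product: 27 triol (1S,2S,3S,6Z,9S,10R,11R,14S,15R) with C14 CH(CH3)CH2OH arm, via alkylborane 26 (not isolated)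
Conditions: (−)-Ipc2BH [from (+)-α-pinene], THF, −25 → 0 °C; then NaOH, H2O2
Reagents that add atoms: hydrogen peroxide, OO
Why: Brown hydroboration–oxidation should take the 1,1-disubstituted alkene in preference to the trisubstituted ring alkene and place boron at C16, with C15 set by reagent control of the chiral dialkylborane (the antipode whose intrinsic preference for 2-substituted 1-alkenes corresponds to 15R) acting together with the adjacent C14 centre.

Step 21
Reactants: 27 triol
Product: 30 hydroxy lactone (11-deacetyl target), via hydroxy aldehyde 28 (not isolated), via lactol 29 (not isolated)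
Conditions: TEMPO (cat.), PhI(OAc)2, CH2Cl2, 23 °C
Reagents that add atoms: none
Why: TEMPO/PhI(OAc)2 oxidative lactonisation should oxidise only the primary alcohol; the aldehyde is captured by the C3 hydroxyl (which step 11 turned towards C1 and the C14 arm) as the seven-membered lactol and oxidised again to the lactone, and the C11 hydroxyl, trans-1,4 to the arm, cannot reach it.

Step 22
Reactants: 30 hydroxy lactone
Product: 31 target, (1S,2S,3S,6Z,9S,10R,11R,14R,15R)-11-acetoxy lactone
Conditions: Ac2O, DMAP, Et3N, CH2Cl2, 40 °C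
Reagents that add atoms: acetic anhydride, CC(=O)OC(C)=O
Why: DMAP-catalysed acylation should esterify the remaining tertiary C11 alcohol, the only free hydroxyl left.

## Compound list

1 | methyl 4-chloro-4-oxobutanoate | COC(=O)CCC(Cl)=O | starting material
2 | bis(trimethylsilyl)acetylene | C[Si](C)(C)C#C[Si](C)(C)C | starting material
3 | methyl 4-oxo-6-(trimethylsilyl)hex-5-ynoate | COC(=O)CCC(=O)C#C[Si](C)(C)C | intermediate
4 | methyl (S)-4-hydroxy-6-(trimethylsilyl)hex-5-ynoate (not isolated) | COC(=O)CC[C@H](O)C#C[Si](C)(C)C | intermediate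
5 | (S)-5-[(trimethylsilyl)ethynyl]oxolan-2-one | O=C1CC[C@@H](C#C[Si](C)(C)C)O1 | intermediate
6 | (3R,5S)-3-hydroxy-5-[(trimethylsilyl)ethynyl]oxolan-2-one | O=C1[C@H](O)C[C@@H](C#C[Si](C)(C)C)O1 | intermediate
7 | (3R,5S)-3-(TBS-oxy)-5-[(trimethylsilyl)ethynyl]oxolan-2-one | O=C1[C@H](O[Si](C)(C)C(C)(C)C)C[C@@H](C#C[Si](C)(C)C)O1 | intermediate
8 | (3R,5S)-3-(TBS-oxy)-2-(2-methylallyl)-5-[(trimethylsilyl)ethynyl]oxolan-2-ol (anomer mixture) | C=C(C)CC1(O)O[C@H](C#C[Si](C)(C)C)C[C@H]1O[Si](C)(C)C(C)(C)C | intermediate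
9 | (2S,3R,5S)-3-(TBS-oxy)-2-(2-methylallyl)-5-[(trimethylsilyl)ethynyl]oxolane | C=C(C)C[C@@H]1O[C@H](C#C[Si](C)(C)C)C[C@H]1O[Si](C)(C)C(C)(C)C | intermediate
10 | ozonide (1,2,4-trioxolane) of 9 (not isolated) | CC1(C[C@@H]2O[C@H](C#C[Si](C)(C)C)C[C@H]2O[Si](C)(C)C(C)(C)C)OCOO1 | intermediate
11 | 1-[(2S,3R,5S)-3-(TBS-oxy)-5-[(trimethylsilyl)ethynyl]oxolan-2-yl]propan-2-one | CC(=O)C[C@@H]1O[C@H](C#C[Si](C)(C)C)C[C@H]1O[Si](C)(C)C(C)(C)C | intermediate
12 | 1-[(2S,3R,5S)-3-(TBS-oxy)-5-[(trimethylsilyl)ethynyl]oxolan-2-yl]-2-methylbut-3-en-2-ol (C7 epimers) | C=CC(C)(O)C[C@@H]1O[C@H](C#C[Si](C)(C)C)C[C@H]1O[Si](C)(C)C(C)(C)C | intermediate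
13 | 1-[(2S,3R,5S)-3-(TBS-oxy)-5-ethynyloxolan-2-yl]-2-methylbut-3-en-2-ol (C7 epimers) | C=CC(C)(O)C[C@@H]1O[C@H](C#C)C[C@H]1O[Si](C)(C)C(C)(C)C | intermediate
14 | bridged enol ether: 8-(TBS-oxy)-4-methyl-2-methylidene-4-vinyl-3,9-dioxabicyclo[4.2.1]nonane (C7 epimers; not isolated) | C=C1OC(C)(C=C)C[C@@H]2O[C@H]1C[C@H]2O[Si](C)(C)C(C)(C)C | intermediate
15 | (1S,8S,9R,5Z)-9-(TBS-oxy)-6-methyl-11-oxabicyclo[6.2.1]undec-5-en-2-one | O=C1CC/C=C(C)\C[C@@H]2O[C@H]1C[C@H]2O[Si](C)(C)C(C)(C)C | intermediate
16 | (1S,2S,8S,9R,5Z)-9-(TBS-oxy)-2,6-dimethyl-11-oxabicyclo[6.2.1]undec-5-en-2-ol | C[C@]1(O)CC/C=C(C)\C[C@@H]2O[C@H]1C[C@H]2O[Si](C)(C)C(C)(C)C | intermediate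
17 | (1S,2S,8S,9R,5Z)-2,6-dimethyl-11-oxabicyclo[6.2.1]undec-5-ene-2,9-diol | C[C@]1(O)CC/C=C(C)\C[C@@H]2O[C@H]1C[C@H]2O | intermediate
18 | (1S,2S,8S,5Z)-2-hydroxy-2,6-dimethyl-11-oxabicyclo[6.2.1]undec-5-en-9-one | C[C@]1(O)CC/C=C(C)\C[C@@H]2O[C@H]1CC2=O | intermediate
19 | enol triflate of 18 (C10(OTf)=C1) | C[C@]1(O)CC/C=C(C)\C[C@@H]2O[C@H]1C=C2OS(=O)(=O)C(F)(F)F | intermediate
20 | (1S,2S,8S,5Z)-9-(1-ethoxyvinyl)-2,6-dimethyl-11-oxabicyclo[6.2.1]undeca-5,9-dien-2-ol | C[C@]1(O)CC/C=C(C)\C[C@@H]2O[C@H]1C=C2C(=C)OCC | intermediate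
21 | endo Diels–Alder adduct, 14-epi-22 (acetyl cis to C2; not isolated) | CCOC1=C2[C@@H]3C/C(C)=C\CC[C@](C)(O)[C@@H](O3)[C@H]2[C@@H](C(C)=O)CC1 | intermediate
22 | tricyclic enol ether, 14-acetyl (trans to C2), C10=C11(OEt), 3-OH | CCOC1=C2[C@@H]3C/C(C)=C\CC[C@](C)(O)[C@@H](O3)[C@H]2[C@H](C(C)=O)CC1 | intermediate
23 | tricyclic enol ether, 14-isopropenyl | CCOC1=C2[C@@H]3C/C(C)=C\CC[C@](C)(O)[C@@H](O3)[C@H]2[C@H](C(C)=C)CC1 | intermediate
24 | tricyclic C11 ketone, cis-fused, 14-isopropenyl, 3-OH | O=C1[C@H]2[C@@H]3C/C(C)=C\CC[C@](C)(O)[C@@H](O3)[C@H]2[C@H](C(C)=C)CC1 | intermediate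
25 | 3,11-diol, 14-isopropenyl | C[C@]1(O)[C@H]2[C@@H]3C/C(C)=C\CC[C@](C)(O)[C@@H](O3)[C@H]2[C@H](C(C)=C)CC1 | intermediate
26 | C16 diisopinocampheylborane adduct of 25 (not isolated) | C[C@]1(O)[C@H]2[C@@H]3C/C(C)=C\CC[C@](C)(O)[C@@H](O3)[C@H]2[C@H]([C@@H](C)CB([C@@H]4C[C@@H]5C[C@H]([C@H]4C)C5(C)C)[C@@H]4C[C@@H]5C[C@H]([C@H]4C)C5(C)C)CC1 | intermediate
27 | 3,11,16-triol (15R) | C[C@]1(O)[C@H]2[C@@H]3C/C(C)=C\CC[C@](C)(O)[C@@H](O3)[C@H]2[C@H]([C@@H](C)CO)CC1 | intermediate
28 | C16 aldehyde, 3,11-diol (not isolated) | C[C@]1(O)[C@H]2[C@@H]3C/C(C)=C\CC[C@](C)(O)[C@@H](O3)[C@H]2[C@H]([C@@H](C)C=O)CC1 | intermediate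
29 | seven-membered lactol (C16 epimers; not isolated) | O[C@]1(C)CC[C@@H]2[C@H]3[C@@H]1[C@@H]1C/C(C)=C\CC[C@](C)(OC(O)[C@@H]2C)[C@H]3O1 | intermediate
30 | hydroxy lactone (11-deacetyl target) | O[C@]1(C)CC[C@@H]2[C@H]3[C@@H]1[C@@H]1C/C(C)=C\CC[C@](C)(OC(=O)[C@@H]2C)[C@H]3O1 | intermediate
31 | CNP0332402.2 | CC(=O)O[C@]1(C)CC[C@@H]2[C@H]3[C@@H]1[C@@H]1C/C(C)=C\CC[C@](C)(OC(=O)[C@@H]2C)[C@H]3O1 | target

## Step count and risks

Total step count: 22. Longest linear sequence: 22 steps (fully linear from 1 and 2).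

Steps most likely to fail:

1. Step 10 (Proposed new method). The 7-exo addition of a tertiary alcohol may be slow, so that alkyne hydration, oligomerisation or gold-induced ionisation of the tertiary allylic alcohol competes; one C7 epimer may also rearrange more slowly than the other. Fallback with known reactions, from 13 back to 15: alkyne 13 is hydrated (gold(I) or Hg(II) catalysis, aqueous MeOH) to methyl ketone F1. F1 is closed with HC(OMe)3/MeOH and PPTS to bridged mixed methyl ketal F2 (ketal exchange with the C7 hydroxyl, forming the seven-membered ring). Methanol is then eliminated from F2 with TMSOTf/i-Pr2NEt to give enol ether 14, this time isolated, which is heated in toluene (thermal Claisen ring expansion) to 15.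

2. Step 20. Facial selectivity at the 1,1-disubstituted alkene may be poor, because reagent control by Ipc2BH is weak for this alkene class and may not be reinforced by C14. Fallback, from 25 back to 30: 25 is hydroborated with 9-BBN to alkylborane F3 and oxidised without regard to C15, giving 27 together with its C15 epimer F4. The mixture is taken through the conditions of step 21, where F4 passes through epimeric aldehyde F5 and epimeric lactol F6 to 15-epi-lactone F7. After separation from 30, F7 is epimerised at C15 through its lactone enolate (KOt-Bu/t-BuOH equilibration, or LDA followed by kinetic protonation) and recycled, so that C15 is set at the lactone stage instead of at the alkene.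

3. Step 21. Lactol formation at the hindered tertiary C3 hydroxyl may be slow, so that the aldehyde is over-oxidised to the acid or epimerises at C15 before it is trapped. Fallback, from 27 back to 30: the primary alcohol is oxidised on purpose to seco acid F8 (TEMPO/PhI(OAc)2 in MeCN/H2O). F8 is then closed by Yamaguchi lactonisation (2,4,6-trichlorobenzoyl chloride, Et3N; DMAP, PhMe, 80 °C), in which the acyl group is activated rather than relying on a lactol equilibrium.

Further compounds
F1 | step 10 | 1-[(2S,4R,5S)-4-(TBS-oxy)-5-(2-hydroxy-2-methylbut-3-enyl)oxolan-2-yl]ethan-1-one (methyl ketone from 13; C7 epimers) | C=CC(C)(O)C[C@@H]1O[C@H](C(C)=O)C[C@H]1O[Si](C)(C)C(C)(C)C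
F2 | step 10 | bridged mixed methyl ketal: 8-(TBS-oxy)-2-methoxy-2,4-dimethyl-4-vinyl-3,9-dioxabicyclo[4.2.1]nonane | COC1(C)OC(C)(C=C)C[C@@H]2O[C@H]1C[C@H]2O[Si](C)(C)C(C)(C)C
F3 | step 20 | C16 9-borabicyclononane adduct of 25 (C15 epimers) | C[C@]1(O)[C@H]2[C@@H]3C/C(C)=C\CC[C@](C)(O)[C@@H](O3)[C@H]2[C@H](C(C)CB4C5CCCC4CCC5)CC1
F4 | step 20 | 15-epi-triol (15-epi-27) | C[C@]1(O)[C@H]2[C@@H]3C/C(C)=C\CC[C@](C)(O)[C@@H](O3)[C@H]2[C@H]([C@H](C)CO)CC1
F5 | step 20 | 15-epi-aldehyde (15-epi-28) | C[C@]1(O)[C@H]2[C@@H]3C/C(C)=C\CC[C@](C)(O)[C@@H](O3)[C@H]2[C@H]([C@H](C)C=O)CC1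
F6 | step 20 | 15-epi-lactol (15-epi-29) | O[C@]1(C)CC[C@@H]2[C@H]3[C@@H]1[C@@H]1C/C(C)=C\CC[C@](C)(OC(O)[C@H]2C)[C@H]3O1
F7 | step 20 | 15-epi-hydroxy lactone (15-epi-30) | O[C@]1(C)CC[C@@H]2[C@H]3[C@@H]1[C@@H]1C/C(C)=C\CC[C@](C)(OC(=O)[C@H]2C)[C@H]3O1
F8 | step 21 | seco acid (C16 carboxylic acid, 3,11-diol) | C[C@]1(O)[C@H]2[C@@H]3C/C(C)=C\CC[C@](C)(O)[C@@H](O3)[C@H]2[C@H]([C@@H](C)C(=O)O)CC1
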